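**Retrosynthetic overview**

1. The last disconnections are tert-butyl ester cleavage and C3-acylation (O-acylation, then O-to-C shift) of (6R)-6-methyloxane-2,4-dione by the C9 carboxyl of the chain. This dihydropyranone is the only ring and is closed first, by lactonisation of a delta-hydroxy-beta-keto ester made from methyl (R)-3-hydroxybutanoate.
2. The key disconnection is the C4(sp2)–C5(sp3) bond of the non-3-enoic acid chain. It is formed by nickel-catalysed decarboxylative alkenylation of an N-acyloxyphthalimide with an (E)-dienylzinc, itself generated in the same flask by syn-hydrozirconation of a 2-ethynyl-2-enoate.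
3. Enabling feature: C5 is an unactivated CH2 flanked by the C6 methyl stereocentre, and C5–C9 with the C6 methyl are C2–C6 with the C3 methyl of (R)-citronellic acid. The terpene's C1 carboxyl therefore sits on C5 as a traceless radical handle (lost as CO2), its isopropylidene end is a latent C9 carboxyl, and C4 is a terminal alkyne carbon, so syn H–Zr addition sets the 3E geometry.
4. The enyne comes from (S)-2-methylbutan-1-ol: oxidation, bromo-ylide Wittig (fixes the 2E ylidene geometry), Sonogashira coupling, desilylation.
5. All three stereocentres are bought from the chiral pool; none is created or touched in the route.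

Key step: step 7

Remark: the 3-acyl-4-hydroxy-5,6-dihydropyran-2-one is drawn as the enol tautomer of the target SMILES, and the C6 centre is only as pure as the purchased (R)-citronellic acid, so material of high enantiomeric purity is assumed.

**Route**

Step 1
Reactants: 1 (2S)-2-methylbutan-1-ol
Product: 2 (2S)-2-methylbutanal
Conditions: TEMPO (1 mol%), KBr (10 mol%), aq. NaOCl (1.1 equiv), NaHCO3 buffer, CH2Cl2, 0 °C, 15 min; organic phase dried (MgSO4) and used directly
Reagents that add atoms: none
Why: TEMPO-catalysed hypochlorite oxidation (oxoammonium mechanism) stops at the aldehyde and is fast and nearly neutral at 0 °C, so the enolisable alpha stereocentre should survive if the volatile aldehyde is neither concentrated nor stored.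

Step 2
Reactants: 2 (2S)-2-methylbutanal; 3 tert-butyl 2-(triphenyl-λ5-phosphanylidene)acetate
Product: 5 tert-butyl (2Z,4S)-2-bromo-4-methylhex-2-enoate, via bromo ylide 4 (not isolated)
Conditions: 3 (1.3 equiv), NBS (1.3 equiv), CH2Cl2, −20 °C, 30 min; then 2 in CH2Cl2, −20 °C to rt, 16 h
Reagents that add atoms: N-bromosuccinimide, O=C1CCC(=O)N1Br
Why: Wittig olefination with the ylide brominated in situ should place the alkyl group trans to the ester, as stabilised ylides do, giving the Z-bromoalkene that becomes the 2E ylidene geometry of the target once bromine is replaced with retention; any minor isomer is removed by chromatography.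

Step 3
Reactants: 5 tert-butyl (2Z,4S)-2-bromo-4-methylhex-2-enoate; 6 ethynyltrimethylsilane
Product: 7 tert-butyl (2E,4S)-4-methyl-2-[(trimethylsilyl)ethynyl]hex-2-enoate
Conditions: PdCl2(PPh3)2 (3 mol%), CuI (5 mol%), Et3N (3 equiv), THF, rt
Reagents that add atoms: none
Why: Sonogashira coupling of the electron-poor alkenyl bromide proceeds by oxidative addition, copper acetylide transfer and reductive elimination with retention of alkene geometry, under conditions too mild to affect the tert-butyl ester or the gamma stereocentre.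

Step 4
Reactants: 7 tert-butyl (2E,4S)-4-methyl-2-[(trimethylsilyl)ethynyl]hex-2-enoate
Product: 8 tert-butyl (2E,4S)-2-ethynyl-4-methylhex-2-enoate
Conditions: K2CO3 (0.2 equiv), MeOH, 0 °C, 30 min
Reagents that add atoms: none
Why: methoxide-catalysed protodesilylation of the alkynylsilane is fast at 0 °C, whereas the hindered tert-butyl ester is not transesterified and the short cold exposure should not deprotonate the gamma position.

Step 5
Reactants: 9 (3R)-3,7-dimethyloct-6-enoic acid ((R)-citronellic acid)
Product: 11 (3R)-6-methoxy-3-methyl-6-oxohexanoic acid, via aldehyde carboxylate 10 (not isolated)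
Conditions: O3, NaOH (5 equiv, 2.5 M in MeOH), CH2Cl2, −78 °C; then H2O, 1 M HCl to pH 3, 0 °C
Reagents that add atoms: ozone, [O-][O+]=O; methanol, CO
Why: ozonolysis in methanolic NaOH cleaves the isopropylidene to aldehyde 10, whose methanol adduct is oxidised by further ozone to the methyl ester while the original carboxyl rides through as its sodium salt, so the two chain ends emerge differentiated in one operation and the remote stereocentre is untouched.

Step 6
Reactants: 11 (3R)-6-methoxy-3-methyl-6-oxohexanoic acid
Product: 12 1-(1,3-dioxoisoindolin-2-yl) 6-methyl (3R)-3-methylhexanedioate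
Conditions: N-hydroxyphthalimide (1.1 equiv), DIC (1.1 equiv), DMAP (10 mol%), CH2Cl2, rt
Reagents that add atoms: N-hydroxyphthalimide, O=C1c2ccccc2C(=O)N1O
Why: carbodiimide (Steglich-type) esterification of the only free carboxyl should give the stable redox-active ester, the methyl ester being inert.

Step 7
Reactants: 8 tert-butyl (2E,4S)-2-ethynyl-4-methylhex-2-enoate; 12 1-(1,3-dioxoisoindolin-2-yl) 6-methyl (3R)-3-methylhexanedioate
Product: 15 1-tert-butyl 9-methyl (2E,3E,6R)-6-methyl-2-[(2S)-2-methylbutylidene]non-3-enedioate, via dienylzirconocene chloride 13 (not isolated), via dienylzinc chloride 14 (not isolated)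
Conditions: 8 (2.0 equiv), Cp2Zr(H)Cl (2.1 equiv), THF, 0 °C to rt, 30 min; ZnCl2 (2.1 equiv, THF), 0 °C, 20 min; then 12 (1.0 equiv), Ni(acac)2 (10 mol%), 2,2′-bipyridine (10 mol%), THF/DMF, rt, 12 h
Reagents that add atoms: none
Why: Cp2Zr(H)Cl adds hydrogen and zirconium syn across the terminal alkyne of 8 with zirconium on the unhindered terminal carbon, so the 3E geometry is fixed before the C–C bond is made, and ZnCl2 converts 13 into dienylzinc 14 with retention. Bipyridine-ligated low-valent nickel reduces the N-acyloxyphthalimide 12 by single-electron transfer; loss of phthalimide anion and CO2 leaves the primary C5 radical, which is captured by the alkenylnickel species, and reductive elimination from trivalent nickel forms the C4–C5 bond with retention of alkene geometry. The closest known reaction type is the nickel-catalysed decarboxylative alkenylation of redox-active esters with alkenylzinc reagents, here fed by a hydrozirconation and zinc transmetalation. No ring is closed and no stereocentre is created; the only new stereo-element, the 3E alkene, is controlled by the syn-hydrometalation. The step needs chemoselective hydrometalation of the alkyne in the presence of the enoate, which the bulky tert-butyl ester and the trisubstituted cross-conjugated C=C should secure, and radical formation at one carboxyl only, which is secured because only the former C1 carboxyl of citronellic acid is a phthalimide ester while C9 is a plain methyl ester. The C6 centre lies beta to the radical and cannot be scrambled, and because the isopropylidene was cleaved in step 5 the radical has no alkene within cyclisation reach.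

Step 8
Reactants: 15 1-tert-butyl 9-methyl (2E,3E,6R)-6-methyl-2-[(2S)-2-methylbutylidene]non-3-enedioate
Product: 16 (4R,6E,8E,10S)-8-(tert-butoxycarbonyl)-4,10-dimethyldodeca-6,8-dienoic acid
Conditions: LiOH·H2O (2 equiv), THF/H2O 3:1, 0 °C to rt; then 1 M HCl to pH 3
Reagents that add atoms: lithium hydroxide, [Li+].[OH-]
Why: saponification (BAc2) should take the unhindered saturated methyl ester far faster than the tert-butyl ester of the alpha-branched dienoate, and hydroxide is too weak a base to deconjugate the diene or epimerise either stereocentre.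

Step 9
Reactants: 17 methyl (3R)-3-hydroxybutanoate; 18 tert-butyl acetate
Product: 20 tert-butyl (5R)-5-hydroxy-3-oxohexanoate, via lithium enolate 19 (not isolated)
Conditions: 18 (4 equiv), LiN(iPr)2 (4 equiv), THF, −78 °C; then 17, −78 to −20 °C; sat. aq. NH4Cl
Reagents that add atoms: none
Why: crossed Claisen condensation of excess lithium tert-butyl acetate enolate with the unprotected hydroxy ester (one equivalent is spent on the hydroxyl and the product is shielded as its enolate) should give the delta-hydroxy-beta-keto ester without involving the carbinol stereocentre.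

Step 10
Reactants: 20 tert-butyl (5R)-5-hydroxy-3-oxohexanoate
Product: 22 (6R)-6-methyloxane-2,4-dione, via hydroxy keto acid 21 (not isolated)
Conditions: TFA/CH2Cl2 1:4, rt, 3 h
Reagents that add atoms: none
Why: acidolysis of the tert-butyl ester (loss of isobutene) followed by 6-exo-trig lactonisation of the delta-hydroxy acid closes the only ring of the target, and since the C–O bond at the stereocentre is never broken the R configuration is retained.

Step 11
Reactants: 16 (4R,6E,8E,10S)-8-(tert-butoxycarbonyl)-4,10-dimethyldodeca-6,8-dienoic acid; 22 (6R)-6-methyloxane-2,4-dione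
Product: 24 tert-butyl (2E,3E,6R)-9-[(6R)-4-hydroxy-6-methyl-2-oxo-5,6-dihydro-2H-pyran-3-yl]-6-methyl-2-[(2S)-2-methylbutylidene]-9-oxonon-3-enoate, via enol ester 23 (not isolated)
Conditions: DCC (1.2 equiv), DMAP (1.2 equiv), CH2Cl2, 0 °C to rt, 16 h
Reagents that add atoms: none
Why: Steglich O-acylation of the enolised dione is followed by DMAP-mediated O-to-C acyl migration (Fries-type, through the acylpyridinium and dione enolate ion pair) to the thermodynamically favoured chelated 3-acyl tricarbonyl, a standard entry to 3-acyl-4-hydroxy-5,6-dihydropyran-2-ones.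

Step 12
Reactants: 24 tert-butyl (2E,3E,6R)-9-[(6R)-4-hydroxy-6-methyl-2-oxo-5,6-dihydro-2H-pyran-3-yl]-6-methyl-2-[(2S)-2-methylbutylidene]-9-oxonon-3-enoate
Product: 25 (2E,3E,6R)-9-[(6R)-4-hydroxy-6-methyl-2-oxo-5,6-dihydro-2H-pyran-3-yl]-6-methyl-2-[(2S)-2-methylbutylidene]-9-oxonon-3-enoic acid
Conditions: TFA/CH2Cl2 1:4, 0 °C to rt
Reagents that add atoms: none
Why: acidolysis of the tert-butyl ester (AAL1, loss of isobutene) should free the dienoic acid under conditions in which the acyl tricarbonyl lactone, the electron-poor diene and all three stereocentres are stable.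

**Compound list**

1 | (2S)-2-methylbutan-1-ol | CC[C@H](C)CO | starting material
2 | (2S)-2-methylbutanal | CC[C@H](C)C=O | intermediate
3 | tert-butyl 2-(triphenyl-λ5-phosphanylidene)acetate | CC(C)(C)OC(=O)C=P(c1ccccc1)(c1ccccc1)c1ccccc1 | starting material
4 | tert-butyl 2-bromo-2-(triphenyl-λ5-phosphanylidene)acetate (bromo ylide) | CC(C)(C)OC(=O)C(Br)=P(c1ccccc1)(c1ccccc1)c1ccccc1 | intermediate
5 | tert-butyl (2Z,4S)-2-bromo-4-methylhex-2-enoate | CC[C@H](C)/C=C(\Br)C(=O)OC(C)(C)C | intermediate
6 | ethynyltrimethylsilane | C#C[Si](C)(C)C | starting material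
7 | tert-butyl (2E,4S)-4-methyl-2-[(trimethylsilyl)ethynyl]hex-2-enoate | CC[C@H](C)/C=C(\C#C[Si](C)(C)C)C(=O)OC(C)(C)C | intermediate
8 | tert-butyl (2E,4S)-2-ethynyl-4-methylhex-2-enoate | CC[C@H](C)/C=C(\C#C)C(=O)OC(C)(C)C | intermediate
9 | (3R)-3,7-dimethyloct-6-enoic acid ((R)-citronellic acid) | CC(C)=CCC[C@@H](C)CC(=O)O | starting material
10 | sodium (3R)-3-methyl-6-oxohexanoate (aldehyde carboxylate) | [Na+].[O-]C(=O)C[C@H](C)CCC=O | intermediate
11 | (3R)-6-methoxy-3-methyl-6-oxohexanoic acid | COC(=O)CC[C@@H](C)CC(=O)O | intermediate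
12 | 1-(1,3-dioxoisoindolin-2-yl) 6-methyl (3R)-3-methylhexanedioate | COC(=O)CC[C@@H](C)CC(=O)ON1C(=O)c2ccccc2C1=O | intermediate
13 | tert-butyl (2E,4S)-2-{(E)-2-[chlorobis(cyclopentadienyl)zirconio]ethenyl}-4-methylhex-2-enoate (dienylzirconocene chloride) | CC[C@H](C)/C=C(\C=C\[Zr](Cl)(C1C=CC=C1)C1C=CC=C1)C(=O)OC(C)(C)C | intermediate
14 | tert-butyl (2E,4S)-2-[(E)-2-(chlorozincio)ethenyl]-4-methylhex-2-enoate (dienylzinc chloride) | CC[C@H](C)/C=C(\C=C\[Zn]Cl)C(=O)OC(C)(C)C | intermediate
15 | 1-tert-butyl 9-methyl (2E,3E,6R)-6-methyl-2-[(2S)-2-methylbutylidene]non-3-enedioate | CC[C@H](C)/C=C(\C=C\C[C@H](C)CCC(=O)OC)C(=O)OC(C)(C)C | intermediate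
16 | (4R,6E,8E,10S)-8-(tert-butoxycarbonyl)-4,10-dimethyldodeca-6,8-dienoic acid | CC[C@H](C)/C=C(\C=C\C[C@H](C)CCC(=O)O)C(=O)OC(C)(C)C | intermediate
17 | methyl (3R)-3-hydroxybutanoate | C[C@@H](O)CC(=O)OC | starting material
18 | tert-butyl acetate | CC(=O)OC(C)(C)C | starting material
19 | lithium 1-tert-butoxyethen-1-olate (lithium enolate) | [Li]OC(=C)OC(C)(C)C | intermediate
20 | tert-butyl (5R)-5-hydroxy-3-oxohexanoate | C[C@@H](O)CC(=O)CC(=O)OC(C)(C)C | intermediate
21 | (5R)-5-hydroxy-3-oxohexanoic acid (hydroxy keto acid) | C[C@@H](O)CC(=O)CC(=O)O | intermediate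
22 | (6R)-6-methyloxane-2,4-dione | C[C@@H]1CC(=O)CC(=O)O1 | intermediate
23 | (6R)-6-methyl-2-oxo-5,6-dihydro-2H-pyran-4-yl (4R,6E,8E,10S)-8-(tert-butoxycarbonyl)-4,10-dimethyldodeca-6,8-dienoate (enol ester) | CC[C@H](C)/C=C(\C=C\C[C@H](C)CCC(=O)OC1=CC(=O)O[C@H](C)C1)C(=O)OC(C)(C)C | intermediate
24 | tert-butyl (2E,3E,6R)-9-[(6R)-4-hydroxy-6-methyl-2-oxo-5,6-dihydro-2H-pyran-3-yl]-6-methyl-2-[(2S)-2-methylbutylidene]-9-oxonon-3-enoate | CC[C@H](C)/C=C(\C=C\C[C@H](C)CCC(=O)C1=C(O)C[C@@H](C)OC1=O)C(=O)OC(C)(C)C | intermediate
25 | (2E,3E,6R)-9-[(6R)-4-hydroxy-6-methyl-2-oxo-5,6-dihydro-2H-pyran-3-yl]-6-methyl-2-[(2S)-2-methylbutylidene]-9-oxonon-3-enoic acid | CC[C@H](C)/C=C(\C=C\C[C@H](C)CCC(=O)C1=C(O)C[C@@H](C)OC1=O)C(=O)O | target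

**Step count**

Total step count: 12. Longest linear sequence: 8 steps (steps 1, 2, 3, 4, 7, 8, 11, 12).

**Steps most likely to fail**

Step 7. The hydride reagent may reduce the enoate competitively. Zirconium-to-zinc transfer may be incomplete. Nickel may capture the primary radical too slowly, so that it is reduced, dimerises or adds to the dienoate. The fallback sets out from 5 and 11 and comes back at 15, replacing both the hydrozirconation and the radical coupling by two-electron chemistry. Stille coupling of 5 with excess (E)-1,2-bis(tributylstannyl)ethene (Pd(PPh3)4, toluene, 90 °C) should give the dienylstannane tert-butyl (2E,4S)-4-methyl-2-[(E)-2-(tributylstannyl)ethenyl]hex-2-enoate F1. Iododestannylation (I2, CH2Cl2, 0 °C) should then give the dienyl iodide tert-butyl (2E,4S)-2-[(E)-2-iodoethenyl]-4-methylhex-2-enoate F2, both with retention of geometry. Separately, iododecarboxylation of 11 (PhI(OAc)2, I2, visible light, cyclohexane) should give methyl (4R)-5-iodo-4-methylpentanoate F3. Zinc insertion (Zn dust, LiCl, THF, 40 °C) gives the ester-tolerant alkylzinc reagent [(2R)-5-methoxy-2-methyl-5-oxopentyl]zinc iodide F4. Negishi coupling of F4 with F2 (PdCl2(dppf), THF, rt) then gives 15.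

Step 11. The sequence may stall at the O-acyl stage without O-to-C migration, or the activated acid may be diverted to the N-acylurea. The fallback sets out from 16 and 17 and comes back at 24, building the ring after the chain is attached. Condensation of 16 with 2,2-dimethyl-1,3-dioxane-4,6-dione (Meldrum's acid; DCC, DMAP, CH2Cl2) should give the acyl derivative tert-butyl (2E,3E,6R)-9-(2,2-dimethyl-4,6-dioxo-1,3-dioxan-5-ylidene)-9-hydroxy-6-methyl-2-[(2S)-2-methylbutylidene]non-3-enoate F5. Heating F5 with 17 in toluene at 80 °C (acylketene trapping) should give the beta-keto ester 1-tert-butyl 11-[(2R)-4-methoxy-4-oxobutan-2-yl] (2E,3E,6R)-6-methyl-2-[(2S)-2-methylbutylidene]-9-oxoundec-3-enedioate F6. Dieckmann cyclisation of F6 (KOtBu, tBuOH/THF, rt), in which the doubly activated methylene attacks the methyl ester, closes the dihydropyranone and gives 24.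

Step 2. The weakly nucleophilic bromo ylide may olefinate the alpha-branched aldehyde slowly, during which the aldehyde enolises (erosion of the S centre) and Z selectivity is incomplete. The fallback sets out from 2 and 3 and comes back at 5. Fast Wittig olefination with the unbrominated ylide (3, CH2Cl2, 0 °C) should give tert-butyl (2E,4S)-4-methylhex-2-enoate F7. Bromine addition (Br2, CH2Cl2, −78 °C) gives the dibromide tert-butyl (4S)-2,3-dibromo-4-methylhexanoate F8. Dehydrobromination with Et3N (CH2Cl2, 0 °C to rt) through the enolate (E1cB) pathway should favour the more stable Z-bromo enoate 5, and any E isomer is separated.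

**Further compounds**

F1 | step 7 | tert-butyl (2E,4S)-4-methyl-2-[(E)-2-(tributylstannyl)ethenyl]hex-2-enoate | CC[C@H](C)/C=C(\C=C\[Sn](CCCC)(CCCC)CCCC)C(=O)OC(C)(C)C
F2 | step 7 | tert-butyl (2E,4S)-2-[(E)-2-iodoethenyl]-4-methylhex-2-enoate | CC[C@H](C)/C=C(\C=C\I)C(=O)OC(C)(C)C
F3 | step 7 | methyl (4R)-5-iodo-4-methylpentanoate | COC(=O)CC[C@@H](C)CI
F4 | step 7 | [(2R)-5-methoxy-2-methyl-5-oxopentyl]zinc iodide | COC(=O)CC[C@@H](C)C[Zn]I
F5 | step 11 | tert-butyl (2E,3E,6R)-9-(2,2-dimethyl-4,6-dioxo-1,3-dioxan-5-ylidene)-9-hydroxy-6-methyl-2-[(2S)-2-methylbutylidene]non-3-enoate | CC[C@H](C)/C=C(\C=C\C[C@H](C)CCC(O)=C1C(=O)OC(C)(C)OC1=O)C(=O)OC(C)(C)C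
F6 | step 11 | 1-tert-butyl 11-[(2R)-4-methoxy-4-oxobutan-2-yl] (2E,3E,6R)-6-methyl-2-[(2S)-2-methylbutylidene]-9-oxoundec-3-enedioate | CC[C@H](C)/C=C(\C=C\C[C@H](C)CCC(=O)CC(=O)O[C@H](C)CC(=O)OC)C(=O)OC(C)(C)C
F7 | step 2 | tert-butyl (2E,4S)-4-methylhex-2-enoate | CC[C@H](C)/C=C/C(=O)OC(C)(C)C
F8 | step 2 | tert-butyl (4S)-2,3-dibromo-4-methylhexanoate | CC[C@H](C)C(Br)C(Br)C(=O)OC(C)(C)C
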